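The target is epicatechin-(4β→6)-epicatechin-(4β→8)-epicatechin-(4β→6)-epicatechin. Units 2–4 (numbered from the top) come from (−)-epicatechin through halogen-capped, orthogonally activated flavan-4-yl cation couplings; unit 1 is built de novo and its ring C is closed last, at C4–C4a. C4 of unit 1 is benzylic to the phloroglucinol ring A of unit 2 (at C6), and O1 carries a symmetric 3,5-dioxygenated aryl ring. An aryl-magnesium at C6 of the trimer adds to an acyclic α-benzyloxy-β-aryloxy aldehyde; acid then ionizes both C4 carbinol epimers to one cation, which the phenoxy ring captures. One flask thus makes the interflavan bond, ring C and the 4β stereocenter.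

Key step: step 13

Remark: the 3-hydroxyl groups of the epicatechin-derived units are carried unprotected, as in established couplings of benzylated flavan-4-yl cations, and the sense of induction of the (S,S)-(salen)MnCl catalyst is assumed by analogy with cis-cinnamate esters.

Step 1
Reactants: 1 (−)-epicatechin
Product: 2 5,7,3′,4′-tetra-O-benzyl-(−)-epicatechin
Conditions: BnBr, K2CO3, DMF, 0 °C → rt
Reagents that add atoms: benzyl bromide, BrCc1ccccc1
Why: Williamson etherification of the four phenoxides, which are far more acidic than the C3 alcohol, should leave the secondary hydroxyl free and touch no stereocenter.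

Step 2
Reactants: 2 5,7,3′,4′-tetra-O-benzyl-(−)-epicatechin
Product: 3 8-bromo-5,7,3′,4′-tetra-O-benzylepicatechin
Conditions: NBS, CH2Cl2, −78 °C → rt
Reagents that add atoms: N-bromosuccinimide, O=C1CCC(=O)N1Br
Why: Electrophilic aromatic bromination goes to C8, the most reactive position of ring A in the benzylated flavan, and the bromine later blocks C8 so that coupling is steered to C6.

Step 3
Reactants: 2 5,7,3′,4′-tetra-O-benzyl-(−)-epicatechin
Product: 4 4β-(2-ethoxyethoxy)-5,7,3′,4′-tetra-O-benzylepicatechin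
Conditions: DDQ, 2-ethoxyethanol, CH2Cl2, rt
Reagents that add atoms: 2-ethoxyethanol, CCOCCO
Why: DDQ-mediated benzylic oxidation (hydride abstraction at C4, stabilized by the trioxygenated ring A) with capture of the cation by the alcohol trans to the C3 hydroxyl should set the 4β ether.

Step 4
Reactants: 4 4β-(2-ethoxyethoxy)-5,7,3′,4′-tetra-O-benzylepicatechin
Product: 5 4β-(2,6-dimethylphenylthio)-5,7,3′,4′-tetra-O-benzylepicatechin
Conditions: 2,6-Me2C6H3SH, BF3·OEt2, CH2Cl2, −78 °C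
Reagents that add atoms: 2,6-dimethylbenzenethiol, Cc1cccc(C)c1S
Why: Lewis acid-promoted SN1 exchange through the flavan-4-yl cation, with the thiol adding trans to the C3 hydroxyl (4β), installs a leaving group that is inert to BF3·OEt2 and is triggered later by a thiophile.

Step 5
Reactants: 4 4β-(2-ethoxyethoxy)-5,7,3′,4′-tetra-O-benzylepicatechin
Product: 7 8-bromo-6-iodo-4β-(2-ethoxyethoxy)-5,7,3′,4′-tetra-O-benzylepicatechin, via 8-bromo ether 6 (not isolated)
Conditions: NBS, CH2Cl2, −78 → 0 °C; then NIS, 0 °C → rt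
Reagents that add atoms: N-bromosuccinimide, O=C1CCC(=O)N1Br; N-iodosuccinimide, O=C1CCC(=O)N1I
Why: Two successive electrophilic aromatic halogenations, NBS at C8 first and NIS at C6 as the only remaining ring A position, should give an electrophile that cannot self-condense and carries iodine as the handle for later metalation.

Step 6
Reactants: 7 8-bromo-6-iodo-4β-(2-ethoxyethoxy)-5,7,3′,4′-tetra-O-benzylepicatechin; 5 4β-(2,6-dimethylphenylthio)-5,7,3′,4′-tetra-O-benzylepicatechin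
Product: 8 dimer [8-bromo-6-iodo-tetra-O-benzylepicatechin]-(4β→8)-[4β-(2,6-dimethylphenylthio)-tetra-O-benzylepicatechin]
Conditions: BF3·OEt2, 4 Å MS, CH2Cl2, −78 → −30 °C
Reagents that add atoms: none
Why: Friedel–Crafts arylation of the flavan-4-yl cation released from 7 by the hard Lewis acid (the thioether of 5 is not activated), in which C8 of 5 attacks trans to the C3 hydroxyl, should give the 4β→8 bond.

Step 7
Reactants: 8 dimer with C4 thioether; 3 8-bromo-5,7,3′,4′-tetra-O-benzylepicatechin (3 equiv)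
Product: 9 trimer [8-bromo-6-iodo-tetra-O-benzylepicatechin]-(4β→8)-[tetra-O-benzylepicatechin]-(4β→6)-[8-bromo-tetra-O-benzylepicatechin]
Conditions: I2, Ag2O, 4 Å MS, CH2Cl2, −78 → 0 °C
Reagents that add atoms: none
Why: Thiophilic (soft) activation of the C4 thioether gives the flavan-4-yl cation of the lower unit of 8, and Friedel–Crafts capture by C6 of 3 (C8 blocked by bromine) trans to the C3 hydroxyl should give the 4β→6 bond.

Step 8
Reactants: 10 3,4-bis(benzyloxy)benzaldehyde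
Product: 11 ethyl (Z)-3-[3,4-bis(benzyloxy)phenyl]prop-2-enoate
Conditions: (PhO)2P(O)CH2CO2Et, NaH, THF, −78 → 0 °C
Reagents that add atoms: ethyl 2-(diphenoxyphosphoryl)acetate, CCOC(=O)CP(=O)(Oc1ccccc1)Oc1ccccc1
Why: Ando-type Horner–Wadsworth–Emmons olefination with a diaryl phosphonate should favour the Z-enoate needed for a cis-epoxide.

Step 9
Reactants: 11 ethyl (Z)-3-[3,4-bis(benzyloxy)phenyl]prop-2-enoate
Product: 12 ethyl (2S,3S)-3-[3,4-bis(benzyloxy)phenyl]oxirane-2-carboxylate (cis)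
Conditions: (S,S)-(salen)MnCl [salen = N,N′-bis(3,5-di-tert-butylsalicylidene)-1,2-cyclohexanediamine] (5 mol %), NaOCl (aq, pH 11), 4-phenylpyridine N-oxide, CH2Cl2, 0 °C
Reagents that add atoms: sodium hypochlorite, [Na+].[O-]Cl
Why: Jacobsen–Katsuki epoxidation of a cis-disubstituted conjugated alkene transfers oxygen to one enantioface under catalyst control and so sets both epoxide carbons.

Step 10
Reactants: 12 ethyl (2S,3S)-3-[3,4-bis(benzyloxy)phenyl]oxirane-2-carboxylate; 13 3,5-bis(benzyloxy)phenol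
Product: 14 ethyl (2S,3R)-3-[3,5-bis(benzyloxy)phenoxy]-3-[3,4-bis(benzyloxy)phenyl]-2-hydroxypropanoate
Conditions: K2CO3 (0.2 equiv), DMF, 45 °C
Reagents that add atoms: none
Why: SN2 opening of the aryl glycidate by the phenoxide at the benzylic carbon, with inversion, should give the threo β-aryloxy-α-hydroxy ester, which sets the future C2 while the future C3 keeps the epoxide oxygen.

Step 11
Reactants: 14 ethyl (2S,3R)-3-[3,5-bis(benzyloxy)phenoxy]-3-[3,4-bis(benzyloxy)phenyl]-2-hydroxypropanoate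
Product: 15 ethyl (2S,3R)-2-(benzyloxy)-3-[3,5-bis(benzyloxy)phenoxy]-3-[3,4-bis(benzyloxy)phenyl]propanoate
Conditions: BnBr, Ag2O, CH2Cl2, rt, dark
Reagents that add atoms: benzyl bromide, BrCc1ccccc1
Why: Silver oxide-mediated Williamson benzylation of the α-hydroxy ester runs under nearly neutral conditions, which avoids enolate formation and β-elimination of the aryloxide.

Step 12
Reactants: 15 ethyl (2S,3R)-2-(benzyloxy)-3-[3,5-bis(benzyloxy)phenoxy]-3-[3,4-bis(benzyloxy)phenyl]propanoate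
Product: 16 (2S,3R)-2-(benzyloxy)-3-[3,5-bis(benzyloxy)phenoxy]-3-[3,4-bis(benzyloxy)phenyl]propanal
Conditions: iBu2AlH, CH2Cl2, −78 °C
Reagents that add atoms: none
Why: Partial reduction of the α-alkoxy ester at −78 °C should stop at the chelated aluminium hemiacetal, which releases the aldehyde on work-up for immediate use.

Step 13
Reactants: 9 trimer with C6 iodide on its upper unit; 16 (2S,3R)-2-(benzyloxy)-3-[3,5-bis(benzyloxy)phenoxy]-3-[3,4-bis(benzyloxy)phenyl]propanal (2 equiv)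
Product: 19 protected tetramer (heptadeca-O-benzyl-dibromo derivative of the target), via aryl-magnesium 17 (not isolated), via carbinol 18 (not isolated)
Conditions: MeMgCl (3 equiv), then iPrMgCl·LiCl, THF, −30 °C; 16, −78 → −20 °C; then CF3CO2H, CH2Cl2, −40 → 0 °C
Reagents that add atoms: none
Why: Iodine–magnesium exchange should occur only at the C6 iodide (both aryl bromides stay), and the aryl-magnesium 17 adds to aldehyde 16 to give carbinol 18 as a mixture of C4 epimers; acid then ionizes this 2,4,6-trioxygenated benzylic alcohol to a cation stabilized by ring A of unit 2, and the tethered 3,5-bis(benzyloxy)phenoxy ring closes ring C by intramolecular Friedel–Crafts alkylation (C4–C4a bond), the closest known reaction types being the acid-mediated cyclization of 3-aryloxy-1-arylpropan-1-ols to 4-arylchromans and the capture of flavan-4-yl cations by phloroglucinol-type arenes. Ring C closes as a six-membered ring through C8a, O1, C2 and C3, in the 6-exo-trig mode with respect to the cationic bond between C4 and C6 of unit 2. C4 is the only new stereocenter: both carbinol epimers converge on one planar cation, and in the chair-like transition state with the C2 aryl group equatorial and the C3 benzyloxy group axial the bulky aryl group of unit 2 must sit pseudo-axial to avoid the peri C5 benzyloxy group, which places it trans to the C3 oxygen (4β), while C2 and C3 come unchanged from 16. The step needs the phenoxy ring to win over the catechol ring on C2 (which would give an indane) and over a 1,2-hydride shift from C3; its three oxygen donors and the six-membered transition state should secure this, and its two ortho positions are equivalent, so only one regioisomer can form. Site selectivity on unit 2 is fixed by the position of the iodide and does not depend on relative arene nucleophilicity within the trimer.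

Step 14
Reactants: 19 protected tetramer
Product: 20 epicatechin-(4β→6)-epicatechin-(4β→8)-epicatechin-(4β→6)-epicatechin (CNP0120618.1)
Conditions: H2 (1 atm), Pd(OH)2/C, Et3N, THF–MeOH–H2O, rt
Reagents that add atoms: none
Why: Hydrogenolysis should remove the seventeen benzyl ethers and both aryl bromides, with triethylamine buffering the HBr so that the acid-labile interflavan bonds and all stereocenters stay untouched.

Compound list

1 | (−)-epicatechin | Oc1cc(O)c2c(c1)O[C@H](c1ccc(O)c(O)c1)[C@H](O)C2 | starting material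
2 | 5,7,3′,4′-tetra-O-benzyl-(−)-epicatechin | c4ccccc4COc1cc(OCc4ccccc4)c2c(c1)O[C@H](c1ccc(OCc4ccccc4)c(OCc4ccccc4)c1)[C@H](O)C2 | intermediate
3 | 8-bromo-5,7,3′,4′-tetra-O-benzylepicatechin | c4ccccc4COc1cc(OCc4ccccc4)c2c(c1Br)O[C@H](c1ccc(OCc4ccccc4)c(OCc4ccccc4)c1)[C@H](O)C2 | intermediate
4 | 4β-(2-ethoxyethoxy)-5,7,3′,4′-tetra-O-benzylepicatechin (C4 ether trans to C3–OH) | c4ccccc4COc1cc(OCc4ccccc4)c2c(c1)O[C@H](c1ccc(OCc4ccccc4)c(OCc4ccccc4)c1)[C@H](O)[C@H]2OCCOCC | intermediate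
5 | 4β-(2,6-dimethylphenylthio)-5,7,3′,4′-tetra-O-benzylepicatechin | c4ccccc4COc1cc(OCc4ccccc4)c2c(c1)O[C@H](c1ccc(OCc4ccccc4)c(OCc4ccccc4)c1)[C@H](O)[C@H]2Sc1c(C)cccc1C | intermediate
6 | 8-bromo-4β-(2-ethoxyethoxy)-5,7,3′,4′-tetra-O-benzylepicatechin | c4ccccc4COc1cc(OCc4ccccc4)c2c(c1Br)O[C@H](c1ccc(OCc4ccccc4)c(OCc4ccccc4)c1)[C@H](O)[C@H]2OCCOCC | intermediate
7 | 8-bromo-6-iodo-4β-(2-ethoxyethoxy)-5,7,3′,4′-tetra-O-benzylepicatechin | c4ccccc4COc1c(I)c(OCc4ccccc4)c2c(c1Br)O[C@H](c1ccc(OCc4ccccc4)c(OCc4ccccc4)c1)[C@H](O)[C@H]2OCCOCC | intermediate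
8 | dimer: 8-bromo-6-iodo-tetra-O-benzylepicatechin linked 4β→8 to 4β-(2,6-dimethylphenylthio)-tetra-O-benzylepicatechin | Ic1c(OCc4ccccc4)c(Br)c2c(c1OCc4ccccc4)[C@H](c1c(OCc4ccccc4)cc(OCc4ccccc4)c3c1O[C@H](c1ccc(OCc4ccccc4)c(OCc4ccccc4)c1)[C@H](O)[C@H]3Sc1c(C)cccc1C)[C@@H](O)[C@@H](c1ccc(OCc4ccccc4)c(OCc4ccccc4)c1)O2 | intermediate
9 | trimer: 8-bromo-6-iodo-tetra-O-benzylepicatechin-(4β→8)-tetra-O-benzylepicatechin-(4β→6)-8-bromo-tetra-O-benzylepicatechin | Ic1c(OCc4ccccc4)c(Br)c2c(c1OCc4ccccc4)[C@H](c1c(OCc4ccccc4)cc(OCc4ccccc4)c3c1O[C@H](c1ccc(OCc4ccccc4)c(OCc4ccccc4)c1)[C@H](O)[C@H]3c1c(OCc4ccccc4)c(Br)c3c(c1OCc4ccccc4)C[C@@H](O)[C@@H](c1ccc(OCc4ccccc4)c(OCc4ccccc4)c1)O3)[C@@H](O)[C@@H](c1ccc(OCc4ccccc4)c(OCc4ccccc4)c1)O2 | intermediate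
10 | 3,4-bis(benzyloxy)benzaldehyde | O=Cc1ccc(OCc2ccccc2)c(OCc2ccccc2)c1 | starting material
11 | ethyl (Z)-3-[3,4-bis(benzyloxy)phenyl]prop-2-enoate | CCOC(=O)/C=C\c1ccc(OCc2ccccc2)c(OCc2ccccc2)c1 | intermediate
12 | ethyl (2S,3S)-3-[3,4-bis(benzyloxy)phenyl]oxirane-2-carboxylate (cis) | CCOC(=O)[C@H]1O[C@H]1c1ccc(OCc2ccccc2)c(OCc2ccccc2)c1 | intermediate
13 | 3,5-bis(benzyloxy)phenol | Oc1cc(OCc2ccccc2)cc(OCc2ccccc2)c1 | starting material
14 | ethyl (2S,3R)-3-[3,5-bis(benzyloxy)phenoxy]-3-[3,4-bis(benzyloxy)phenyl]-2-hydroxypropanoate (threo) | CCOC(=O)[C@@H](O)[C@H](Oc1cc(OCc2ccccc2)cc(OCc2ccccc2)c1)c1ccc(OCc2ccccc2)c(OCc2ccccc2)c1 | intermediate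
15 | ethyl (2S,3R)-2-(benzyloxy)-3-[3,5-bis(benzyloxy)phenoxy]-3-[3,4-bis(benzyloxy)phenyl]propanoate | CCOC(=O)[C@@H](OCc1ccccc1)[C@H](Oc1cc(OCc2ccccc2)cc(OCc2ccccc2)c1)c1ccc(OCc2ccccc2)c(OCc2ccccc2)c1 | intermediate
16 | (2S,3R)-2-(benzyloxy)-3-[3,5-bis(benzyloxy)phenoxy]-3-[3,4-bis(benzyloxy)phenyl]propanal | O=C[C@@H](OCc1ccccc1)[C@H](Oc1cc(OCc2ccccc2)cc(OCc2ccccc2)c1)c1ccc(OCc2ccccc2)c(OCc2ccccc2)c1 | intermediate
17 | aryl-magnesium chloride of 9 at C6 of the upper unit, the three 3-hydroxyls as chloromagnesium alkoxides | Cl[Mg]c1c(OCc4ccccc4)c(Br)c2c(c1OCc4ccccc4)[C@H](c1c(OCc4ccccc4)cc(OCc4ccccc4)c3c1O[C@H](c1ccc(OCc4ccccc4)c(OCc4ccccc4)c1)[C@H](O[Mg]Cl)[C@H]3c1c(OCc4ccccc4)c(Br)c3c(c1OCc4ccccc4)C[C@@H](O[Mg]Cl)[C@@H](c1ccc(OCc4ccccc4)c(OCc4ccccc4)c1)O3)[C@@H](O[Mg]Cl)[C@@H](c1ccc(OCc4ccccc4)c(OCc4ccccc4)c1)O2 | intermediate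
18 | carbinol: trimer carrying at C6 of its upper unit the 1-hydroxy-2-(benzyloxy)-3-[3,5-bis(benzyloxy)phenoxy]-3-[3,4-bis(benzyloxy)phenyl]propyl chain, both epimers at the carbinol carbon | c4ccccc4COc1cc(OCc4ccccc4)cc(c1)O[C@H](c1ccc(OCc4ccccc4)c(OCc4ccccc4)c1)[C@H](OCc4ccccc4)C(O)c1c(OCc4ccccc4)c(Br)c2c(c1OCc4ccccc4)[C@H](c1c(OCc4ccccc4)cc(OCc4ccccc4)c3c1O[C@H](c1ccc(OCc4ccccc4)c(OCc4ccccc4)c1)[C@H](O)[C@H]3c1c(OCc4ccccc4)c(Br)c3c(c1OCc4ccccc4)C[C@@H](O)[C@@H](c1ccc(OCc4ccccc4)c(OCc4ccccc4)c1)O3)[C@@H](O)[C@@H](c1ccc(OCc4ccccc4)c(OCc4ccccc4)c1)O2 | intermediate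
19 | protected tetramer: the target with benzyl ethers on all sixteen phenols and on O3 of unit 1, bromine at C8 of units 2 and 4 | c4ccccc4COc1cc(OCc4ccccc4)c2c(c1)O[C@H](c1ccc(OCc4ccccc4)c(OCc4ccccc4)c1)[C@H](OCc4ccccc4)[C@H]2c1c(OCc4ccccc4)c(Br)c2c(c1OCc4ccccc4)[C@H](c1c(OCc4ccccc4)cc(OCc4ccccc4)c3c1O[C@H](c1ccc(OCc4ccccc4)c(OCc4ccccc4)c1)[C@H](O)[C@H]3c1c(OCc4ccccc4)c(Br)c3c(c1OCc4ccccc4)C[C@@H](O)[C@@H](c1ccc(OCc4ccccc4)c(OCc4ccccc4)c1)O3)[C@@H](O)[C@@H](c1ccc(OCc4ccccc4)c(OCc4ccccc4)c1)O2 | intermediate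
20 | epicatechin-(4β→6)-epicatechin-(4β→8)-epicatechin-(4β→6)-epicatechin (CNP0120618.1) | Oc1cc(O)c2c(c1)O[C@H](c1ccc(O)c(O)c1)[C@H](O)[C@H]2c1c(O)cc2c(c1O)[C@H](c1c(O)cc(O)c3c1O[C@H](c1ccc(O)c(O)c1)[C@H](O)[C@H]3c1c(O)cc3c(c1O)C[C@@H](O)[C@@H](c1ccc(O)c(O)c1)O3)[C@@H](O)[C@@H](c1ccc(O)c(O)c1)O2 | target

Total step count: 14. Longest linear sequence: 7 steps (1 → 2 → 4 → 7 → 8 → 9 → 19 → 20; the aldehyde branch 10 → 11 → 12 → 14 → 15 → 16 → 19 → 20 is equally long).

Steps most likely to fail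

Step 13. The hindered aryl-magnesium may act as a base, removing the proton α to the aldehyde (followed by loss of the aryloxide) faster than it adds, so that no carbinol forms. The fallback sets out from 15: aminolysis with MeNH(OMe)·HCl and iPrMgCl gives the Weinreb amide F1. The aryl-magnesium 17 made from 9 acylates it to the aryl ketone F2; the α-proton of the amide is much less acidic and the chelated tetrahedral intermediate cannot eliminate. Luche reduction (NaBH4, CeCl3, THF–MeOH, −40 °C) gives carbinol 18 as an epimer mixture, where the route is rejoined; CF3CO2H then closes ring C to 19 as in step 13.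

Step 10. The electron-rich benzylic C–O bond may ionize before the phenoxide attacks (loss of stereospecificity), attack may occur at the carbon α to the ester, or the base may expel the aryloxide from the product. The fallback sets out from 12: NaBH4 reduction of the ester gives the cis-epoxy alcohol F3. Opening with the sodium phenoxide of 13 in aqueous NaOH–dioxane at 70 °C, the established mode for 3-aryl glycidols (attack at the benzylic carbon with inversion, no acidic α-proton), gives the threo diol F4. Chemoselective oxidation of the primary alcohol (TEMPO, NaOCl, NaClO2, pH 6.7) gives the α-hydroxy acid F5, and O-alkylation with EtI and KHCO3 in DMF returns to 14.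

Step 7. The electrophilic iodine activator may halogenate the free C6 of nucleophile 3 before the C–C bond forms, or the cation may be intercepted by C6 of the lower unit of a second molecule of 8. The fallback reverses the order of the two couplings and uses hard activation only. It sets out from 4: NIS iodinates C8 to give the 8-iodo ether F6. BF3·OEt2 coupling of F6 with excess 3 gives the (4β→6) iodo-bromo dimer F7, capped by iodine on its upper and bromine on its lower unit. Iodine–magnesium exchange (MeMgCl, then iPrMgCl·LiCl, THF, −30 °C; MeOH quench) removes only the iodine to give the dimer F8 with a free C8, and BF3·OEt2 coupling of F8 with the capped electrophile 7 returns to 9.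

Further compounds
F1 | step 13 | (2S,3R)-2-(benzyloxy)-3-[3,5-bis(benzyloxy)phenoxy]-3-[3,4-bis(benzyloxy)phenyl]-N-methoxy-N-methylpropanamide | CON(C)C(=O)[C@@H](OCc1ccccc1)[C@H](Oc1cc(OCc2ccccc2)cc(OCc2ccccc2)c1)c1ccc(OCc2ccccc2)c(OCc2ccccc2)c1
F2 | step 13 | aryl ketone: trimer carrying at C6 of its upper unit the 2-(benzyloxy)-3-[3,5-bis(benzyloxy)phenoxy]-3-[3,4-bis(benzyloxy)phenyl]propanoyl group | c4ccccc4COc1cc(OCc4ccccc4)cc(c1)O[C@H](c1ccc(OCc4ccccc4)c(OCc4ccccc4)c1)[C@H](OCc4ccccc4)C(=O)c1c(OCc4ccccc4)c(Br)c2c(c1OCc4ccccc4)[C@H](c1c(OCc4ccccc4)cc(OCc4ccccc4)c3c1O[C@H](c1ccc(OCc4ccccc4)c(OCc4ccccc4)c1)[C@H](O)[C@H]3c1c(OCc4ccccc4)c(Br)c3c(c1OCc4ccccc4)C[C@@H](O)[C@@H](c1ccc(OCc4ccccc4)c(OCc4ccccc4)c1)O3)[C@@H](O)[C@@H](c1ccc(OCc4ccccc4)c(OCc4ccccc4)c1)O2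
F3 | step 10 | [(2R,3S)-3-[3,4-bis(benzyloxy)phenyl]oxiran-2-yl]methanol (cis) | OC[C@H]1O[C@H]1c1ccc(OCc2ccccc2)c(OCc2ccccc2)c1
F4 | step 10 | (2R,3R)-3-[3,5-bis(benzyloxy)phenoxy]-3-[3,4-bis(benzyloxy)phenyl]propane-1,2-diol (threo) | OC[C@@H](O)[C@H](Oc1cc(OCc2ccccc2)cc(OCc2ccccc2)c1)c1ccc(OCc2ccccc2)c(OCc2ccccc2)c1
F5 | step 10 | (2S,3R)-3-[3,5-bis(benzyloxy)phenoxy]-3-[3,4-bis(benzyloxy)phenyl]-2-hydroxypropanoic acid | OC(=O)[C@@H](O)[C@H](Oc1cc(OCc2ccccc2)cc(OCc2ccccc2)c1)c1ccc(OCc2ccccc2)c(OCc2ccccc2)c1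
F6 | step 7 | 8-iodo-4β-(2-ethoxyethoxy)-5,7,3′,4′-tetra-O-benzylepicatechin | c4ccccc4COc1cc(OCc4ccccc4)c2c(c1I)O[C@H](c1ccc(OCc4ccccc4)c(OCc4ccccc4)c1)[C@H](O)[C@H]2OCCOCC
F7 | step 7 | dimer: 8-iodo-tetra-O-benzylepicatechin-(4β→6)-8-bromo-tetra-O-benzylepicatechin | Ic1c(OCc4ccccc4)cc(OCc4ccccc4)c3c1O[C@H](c1ccc(OCc4ccccc4)c(OCc4ccccc4)c1)[C@H](O)[C@H]3c1c(OCc4ccccc4)c(Br)c3c(c1OCc4ccccc4)C[C@@H](O)[C@@H](c1ccc(OCc4ccccc4)c(OCc4ccccc4)c1)O3
F8 | step 7 | dimer: tetra-O-benzylepicatechin-(4β→6)-8-bromo-tetra-O-benzylepicatechin | c1c(OCc4ccccc4)cc(OCc4ccccc4)c3c1O[C@H](c1ccc(OCc4ccccc4)c(OCc4ccccc4)c1)[C@H](O)[C@H]3c1c(OCc4ccccc4)c(Br)c3c(c1OCc4ccccc4)C[C@@H](O)[C@@H](c1ccc(OCc4ccccc4)c(OCc4ccccc4)c1)O3
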